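**Retrosynthetic overview**

1. Feature: in ring A the oxygens on C5 and C8 are para, so ring A is a masked 2-acyl-1,4-benzoquinone whose only CH carbon, C8a, is the beta carbon of both the C5 enone and the C4 acyl enone and can accept O1.
2. Target ⇐ hydrogenolysis of the 7-O-benzyl ether ⇐ methylation of the free O8 (O5 stays chelated) of a 7-(benzyloxy)-5,8-dihydroxyflavone.
3. Ring C is the only ring built (rings A and B are bought as arenes): O1–C8a forms when the 2,5-dimethoxyaryl 1,3-diketone is oxidised with (NH4)2Ce(NO3)6 and the enol oxygen closes onto the acylquinone.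
4. Diketone ⇐ C3–C4 bond by aldol addition of the lithium enolate of 3',4',5'-trimethoxyacetophenone to 4-(benzyloxy)-2,3,5-trimethoxybenzaldehyde, then oxidation.
5. Aldehyde ⇐ syringaldehyde by bromination at C2, copper-catalysed methoxylation and O-benzylation.

Key step: step 6

Assumption: diketone 9 is drawn as the diketo tautomer although it should exist mainly as the chelated enol, and aldol 8 is made as a racemate because step 5 removes its stereocentre.

**Step 1**
Reactants: 1 syringaldehyde
Product: 2 2-bromo-4-hydroxy-3,5-dimethoxybenzaldehyde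
Conditions: Br2 (1.05 equiv), AcOH, 20 °C
Reagents that add atoms: bromine, BrBr
Why: Electrophilic aromatic bromination: the two free positions of 1 are equivalent and each is activated by an ortho and a para methoxy group, while the formyl group and the first bromine slow a second substitution and the water-free acid keeps ipso attack at C1 from ending in loss of the formyl group.

**Step 2**
Reactants: 2 2-bromo-4-hydroxy-3,5-dimethoxybenzaldehyde
Product: 3 4-hydroxy-2,3,5-trimethoxybenzaldehyde
Conditions: NaOMe (5 equiv), CuCl (0.2 equiv), MeOH–DMF, 110 °C; then aq. HCl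
Reagents that add atoms: sodium methoxide, C[O-].[Na+]
Why: Copper-catalysed Ullmann-type exchange of aryl bromide for methoxide, the reaction type that turns 5-bromovanillin into syringaldehyde: the substrate reacts as its phenoxide, a vinylogous carboxylate that shields the formyl group from methoxide, and the ortho formyl group assists the copper insertion.

**Step 3**
Reactants: 3 4-hydroxy-2,3,5-trimethoxybenzaldehyde; 4 benzyl bromide
Product: 5 4-(benzyloxy)-2,3,5-trimethoxybenzaldehyde
Conditions: K2CO3, DMF, 50 °C
Reagents that add atoms: none
Why: Williamson ether synthesis: the phenoxide is the only nucleophile in 3 and benzyl bromide is reactive enough for an oxygen flanked by two methoxy groups.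

**Step 4**
Reactants: 6 3',4',5'-trimethoxyacetophenone; 5 4-(benzyloxy)-2,3,5-trimethoxybenzaldehyde
Product: 8 3-[4-(benzyloxy)-2,3,5-trimethoxyphenyl]-3-hydroxy-1-(3,4,5-trimethoxyphenyl)propan-1-one (racemic), via lithium enolate 7 (not isolated)
Conditions: LiN(iPr)2, THF, −78 °C; then 5, −78 °C; AcOH quench at −78 °C
Reagents that add atoms: none
Why: Directed aldol addition of a preformed lithium enolate to a non-enolisable aldehyde under kinetic control; the cold acid quench should prevent retro-aldol cleavage and loss of water to the chalcone, and the carbinol stereocentre is formed without control because step 5 removes it.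

**Step 5**
Reactants: 8 3-[4-(benzyloxy)-2,3,5-trimethoxyphenyl]-3-hydroxy-1-(3,4,5-trimethoxyphenyl)propan-1-one
Product: 9 1-[4-(benzyloxy)-2,3,5-trimethoxyphenyl]-3-(3,4,5-trimethoxyphenyl)propane-1,3-dione
Conditions: IBX (1.5 equiv), EtOAc, 75 °C
Reagents that add atoms: none
Why: Oxidation of a secondary benzylic alcohol by 2-iodoxybenzoic acid, a neutral reagent that converts beta-hydroxy ketones into 1,3-diketones without retro-aldol cleavage and leaves the benzyl and methyl ethers untouched.

**Step 6**
Reactants: 9 1-[4-(benzyloxy)-2,3,5-trimethoxyphenyl]-3-(3,4,5-trimethoxyphenyl)propane-1,3-dione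
Product: 11 7-(benzyloxy)-5,8-dihydroxy-6-methoxy-2-(3,4,5-trimethoxyphenyl)-4H-chromen-4-one, via acylquinone 10 (not isolated)
Conditions: (NH4)2Ce(NO3)6 (2.2 equiv), MeCN–H2O (3:1), argon, 0 °C then rt; work-up with aq. Na2S2O4
Reagents that add atoms: water, O
Why: Proposed new method: tetravalent cerium should take two electrons from the tetra-alkoxy ring A, water then attacks the two ring carbons that carry the para methoxy groups and two molecules of methanol leave, giving acylquinone 10 as in the known oxidative demethylation of 1,4-dimethoxyarenes (for example 2,3,4,5-tetramethoxytoluene to 2,3-dimethoxy-5-methylbenzoquinone), which together with the addition of oxygen nucleophiles to C3 of 2-acyl-1,4-benzoquinones is the closest known reaction type. In 10 the only ring carbon that bears hydrogen, the later C8a, is beta to the quinone carbonyl at C5 and beta to the acyl carbonyl at C4, and the enol oxygen on C2 of the chain should add to it in a 6-endo-trig oxa-Michael reaction that closes ring C. Enolisation of the adduct towards C8 restores the benzene ring and gives hydroquinone 11, so the closure itself needs no further oxidant and creates no stereocentre. Site selectivity rests on the substrate: only the methoxy groups on C5 and C8 are para to each other, the plain benzyl ether is not one the oxidant cleaves, ring B has no para pair of oxygens and is deactivated by its acyl group, and the quinone offers the nucleophile a single free carbon. Chemoselectivity against oxidation of the diketone enol is the open point and is addressed by low temperature, a small excess of oxidant and short contact, while the acidic medium protonates the quinone and should speed the conjugate addition. The Na2S2O4 work-up is a safeguard that, in the intended course, has nothing to reduce; it returns any 11 that was oxidised on to the flavone-5,8-quinone.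

**Step 7**
Reactants: 11 7-(benzyloxy)-5,8-dihydroxy-6-methoxy-2-(3,4,5-trimethoxyphenyl)-4H-chromen-4-one
Product: 12 7-(benzyloxy)-5-hydroxy-6,8-dimethoxy-2-(3,4,5-trimethoxyphenyl)-4H-chromen-4-one
Conditions: MeI (1.2 equiv), K2CO3 (1.5 equiv), degassed acetone, argon, 40 °C
Reagents that add atoms: iodomethane, CI
Why: Williamson O-methylation under site control by hydrogen bonding: the 5-hydroxyl is tied to the C4 carbonyl in a six-membered chelate and is much less acidic and nucleophilic than the free 8-hydroxyl, so a small excess of iodomethane with a weak base should alkylate O8 only, and exclusion of air keeps the hydroquinone from going to the quinone.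

**Step 8**
Reactants: 12 7-(benzyloxy)-5-hydroxy-6,8-dimethoxy-2-(3,4,5-trimethoxyphenyl)-4H-chromen-4-one
Product: 13 5,7-dihydroxy-6,8,3',4',5'-pentamethoxyflavone
Conditions: H2 (1 atm), 10% Pd/C, EtOAc–MeOH, rt
Reagents that add atoms: none
Why: Catalytic hydrogenolysis of the benzyl ether; the aryl methyl ethers are inert and the C2–C3 double bond of the pyranone, a vinylogous ester conjugated with two aryl rings, is reduced far more slowly, so the reaction is stopped after one equivalent of hydrogen.

**Compound list**

1 | syringaldehyde (4-hydroxy-3,5-dimethoxybenzaldehyde) | COc1cc(C=O)cc(OC)c1O | starting material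
2 | 2-bromo-4-hydroxy-3,5-dimethoxybenzaldehyde | COc1cc(C=O)c(Br)c(OC)c1O | intermediate
3 | 4-hydroxy-2,3,5-trimethoxybenzaldehyde | COc1cc(C=O)c(OC)c(OC)c1O | intermediate
4 | benzyl bromide | BrCc1ccccc1 | starting material
5 | 4-(benzyloxy)-2,3,5-trimethoxybenzaldehyde | COc1cc(C=O)c(OC)c(OC)c1OCc1ccccc1 | intermediate
6 | 3',4',5'-trimethoxyacetophenone | CC(=O)c1cc(OC)c(OC)c(OC)c1 | starting material
7 | lithium 1-(3,4,5-trimethoxyphenyl)ethenolate (lithium enolate of 6) | C=C(O[Li])c1cc(OC)c(OC)c(OC)c1 | intermediate
8 | 3-[4-(benzyloxy)-2,3,5-trimethoxyphenyl]-3-hydroxy-1-(3,4,5-trimethoxyphenyl)propan-1-one (racemic) | COc1cc(C(=O)CC(O)c2cc(OC)c(OCc3ccccc3)c(OC)c2OC)cc(OC)c1OC | intermediate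
9 | 1-[4-(benzyloxy)-2,3,5-trimethoxyphenyl]-3-(3,4,5-trimethoxyphenyl)propane-1,3-dione | COc1cc(C(=O)CC(=O)c2cc(OC)c(OCc3ccccc3)c(OC)c2OC)cc(OC)c1OC | intermediate
10 | 2-(benzyloxy)-3-methoxy-5-[3-oxo-3-(3,4,5-trimethoxyphenyl)propanoyl]cyclohexa-2,5-diene-1,4-dione (acylquinone) | COc1cc(C(=O)CC(=O)C2=CC(=O)C(OCc3ccccc3)=C(OC)C2=O)cc(OC)c1OC | intermediate
11 | 7-(benzyloxy)-5,8-dihydroxy-6-methoxy-2-(3,4,5-trimethoxyphenyl)-4H-chromen-4-one | COc1cc(-c2cc(=O)c3c(O)c(OC)c(OCc4ccccc4)c(O)c3o2)cc(OC)c1OC | intermediate
12 | 7-(benzyloxy)-5-hydroxy-6,8-dimethoxy-2-(3,4,5-trimethoxyphenyl)-4H-chromen-4-one | COc1cc(-c2cc(=O)c3c(O)c(OC)c(OCc4ccccc4)c(OC)c3o2)cc(OC)c1OC | intermediate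
13 | 5,7-dihydroxy-6,8,3',4',5'-pentamethoxyflavone | COc1cc(-c2cc(=O)c3c(O)c(OC)c(O)c(OC)c3o2)cc(OC)c1OC | target

**Step count**

Total steps: 8. Longest linear sequence: 8 steps (1 to 13); 4 and 6 are bought.

**Steps most likely to fail**

Step 6 (proposed new method). Three processes may defeat the cascade. Tetravalent cerium may oxidise the diketone enol in competition with ring A. Water may add to the acylquinone in place of the enol oxygen. Redox exchange between 11 and 10 may return open-chain material to the hydroquinone level, from which the hydroxyl ortho to the carbonyl would close ring C the wrong way round and give a flavone without O5.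

The fallback makes the O1–C8a bond by known copper-catalysed O-arylation instead of by addition to a quinone, and sets out from 5. Bromination of 5 at its single free ring position (NBS, MeCN, rt) should give 4-(benzyloxy)-2-bromo-3,5,6-trimethoxybenzaldehyde F1. Aldol addition of lithium enolate 7 (THF, −78 °C) should give 3-[4-(benzyloxy)-2-bromo-3,5,6-trimethoxyphenyl]-3-hydroxy-1-(3,4,5-trimethoxyphenyl)propan-1-one F2. Oxidation with IBX (EtOAc, 75 °C) should give 1-[4-(benzyloxy)-2-bromo-3,5,6-trimethoxyphenyl]-3-(3,4,5-trimethoxyphenyl)propane-1,3-dione F3. Intramolecular Ullmann-type O-arylation of its enolate (CuI, 1,10-phenanthroline, K2CO3, DMF, 110 °C), a known flavone synthesis from 1-(2-bromoaryl)-1,3-diketones, should close ring C to 7-(benzyloxy)-5,6,8-trimethoxy-2-(3,4,5-trimethoxyphenyl)-4H-chromen-4-one F4. BCl3 (CH2Cl2, −78 to 0 °C) should then cleave the benzyl ether and, through the boron chelate with the C4 carbonyl, only the 5-methoxy group. The fallback comes back to the route at 13.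

Step 7. The chelated 5-hydroxyl may be alkylated as well, and the hydroquinone anion may be oxidised by traces of air to the flavone-5,8-quinone before it is alkylated.

The fallback gives up the selective alkylation and sets out from 11. Exhaustive methylation (Me2SO4 in excess, K2CO3, acetone, reflux, argon) should give 7-(benzyloxy)-5,6,8-trimethoxy-2-(3,4,5-trimethoxyphenyl)-4H-chromen-4-one F5, the same substance that the fallback for step 6 reaches. Chelation-directed cleavage of the 5-methyl ether together with the benzyl ether by BCl3 (CH2Cl2, −78 to 0 °C) should then lead back to the route at 13.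

Step 2. Reductive loss of bromine and attack of hot methoxide on the formyl group may compete with the copper-mediated exchange on the electron-rich phenoxide.

The fallback moves the C–O coupling to the protected substrate and to palladium catalysis, and sets out from 2. Benzylation with 4 (K2CO3, DMF, 50 °C) should give 4-(benzyloxy)-2-bromo-3,5-dimethoxybenzaldehyde F6. Palladium-catalysed coupling with methanol (Pd2(dba)3, tBuBrettPhos, Cs2CO3, MeOH–toluene, 80 °C), a known etherification of aryl bromides under weakly basic conditions, should then give 5, where the fallback comes back to the route.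

**Further compounds**

F1 | step 6 | 4-(benzyloxy)-2-bromo-3,5,6-trimethoxybenzaldehyde | COc1c(Br)c(C=O)c(OC)c(OC)c1OCc1ccccc1
F2 | step 6 | 3-[4-(benzyloxy)-2-bromo-3,5,6-trimethoxyphenyl]-3-hydroxy-1-(3,4,5-trimethoxyphenyl)propan-1-one (racemic) | COc1cc(C(=O)CC(O)c2c(Br)c(OC)c(OCc3ccccc3)c(OC)c2OC)cc(OC)c1OC
F3 | step 6 | 1-[4-(benzyloxy)-2-bromo-3,5,6-trimethoxyphenyl]-3-(3,4,5-trimethoxyphenyl)propane-1,3-dione | COc1cc(C(=O)CC(=O)c2c(Br)c(OC)c(OCc3ccccc3)c(OC)c2OC)cc(OC)c1OC
F4 | step 6 | 7-(benzyloxy)-5,6,8-trimethoxy-2-(3,4,5-trimethoxyphenyl)-4H-chromen-4-one | COc1cc(-c2cc(=O)c3c(OC)c(OC)c(OCc4ccccc4)c(OC)c3o2)cc(OC)c1OC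
F5 | step 7 | 7-(benzyloxy)-5,6,8-trimethoxy-2-(3,4,5-trimethoxyphenyl)-4H-chromen-4-one | COc1cc(-c2cc(=O)c3c(OC)c(OC)c(OCc4ccccc4)c(OC)c3o2)cc(OC)c1OC
F6 | step 2 | 4-(benzyloxy)-2-bromo-3,5-dimethoxybenzaldehyde | COc1cc(C=O)c(Br)c(OC)c1OCc1ccccc1
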